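**Strategy.** Ring A carries six different substituents, so it is built from open chains and not decorated. In flavone numbering, the stretch C5 to C8 (O, prenyl, O, methyl) maps onto C1–C4 of methyl 2-prenyl-3-oxopentanoate. C4a–C8a (acyl-bearing carbon next to an oxygen-bearing carbon) maps onto the triple bond of a β-bromo alkynoate. The bis(silyloxy) ketene acetal diene of the keto ester adds to methyl 3-bromopropiolate in a (4+2) cycloaddition that forges C8–C8a and C4a–C5. Loss of methanol then gives the arene with every group in place: the halogen earmarks C8a for O1, and the ester carbon becomes C4. A C3–C4 aldol with a ring B ketone and a copper-catalysed O1–C8a closure complete ring C.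

Key step: step 5

Remark on notation: atoms are labelled in flavone numbering in all intermediates. Prenyl = 3-methylbut-2-en-1-yl and MOM = methoxymethyl. The target has no stereocentre and no stereogenic double bond.

Assumption: salts formed by plain deprotonation (enolates, phenoxides, alkoxides) count as forms of the numbered parent compound and receive no number of their own.

**Step 1**
Reactants: 1 methyl 3-oxopentanoate; 2 prenyl bromide (1-bromo-3-methylbut-2-ene)
Product: 3 methyl 2-prenyl-3-oxopentanoate (racemic)
Conditions: NaH (1.0 equiv), 1 (1.15 equiv), THF, 0 °C; then 2, 0 °C → rt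
Reagents that add atoms: none
Why: Acetoacetic-ester-type SN2 C-alkylation: only C2 is flanked by both carbonyl groups, the primary allylic bromide is attacked at its unhindered CH2, a slight excess of 1 suppresses double alkylation, and the racemic centre formed is planarised again in step 2.

**Step 2**
Reactants: 3 methyl 2-prenyl-3-oxopentanoate
Product: 4 methyl 2-prenyl-3-(trimethylsilyloxy)pent-2-enoate (E/Z mixture)
Conditions: Me3SiCl, Et3N, toluene, rt, 48–72 h; filtration under argon
Reagents that add atoms: chlorotrimethylsilane, C[Si](C)(C)Cl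
Why: Amine-mediated O-silylation of a β-keto ester (silyl enol ether formation) should give the conjugated enoate, and its E/Z composition is irrelevant because this double bond ends up as the central single bond of the diene.

**Step 3**
Reactants: 4 methyl 2-prenyl-3-(trimethylsilyloxy)pent-2-enoate
Product: 5 (1Z,3Z)-1-methoxy-2-prenyl-1,3-bis(trimethylsilyloxy)penta-1,3-diene
Conditions: LiN(i-Pr)2 (LDA), THF, −78 °C; Me3SiCl, −78 °C → rt; pentane, filtration under argon, used crude
Reagents that add atoms: chlorotrimethylsilane, C[Si](C)(C)Cl
Why: Kinetic γ-deprotonation of the 3-silyloxy enoate and O-silylation of the extended ester enolate is the standard two-stage entry to 1-alkoxy-1,3-bis(silyloxy)dienes; allylic 1,3-strain against the prenyl-bearing C2 should put the terminal methyl group trans to C2 (3Z, outward in the s-cis form), whereas the ketene acetal geometry has no bearing on the outcome.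

**Step 4**
Reactants: 6 methyl propiolate
Product: 7 methyl 3-bromopropiolate
Conditions: NBS, AgNO3 (10 mol %), acetone, rt, dark; distillation
Reagents that add atoms: N-bromosuccinimide, O=C1CCC(=O)N1Br
Why: Silver-catalysed electrophilic bromination of a terminal alkyne with NBS, which proceeds through the silver acetylide and leaves the ester untouched, is the standard preparation of this distillable, lachrymatory bromoalkynoate.

**Step 5**
Reactants: 5 (1Z,3Z)-1-methoxy-2-prenyl-1,3-bis(trimethylsilyloxy)penta-1,3-diene; 7 methyl 3-bromopropiolate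
Product: 10 methyl 2-bromo-4,6-dihydroxy-3-methyl-5-prenylbenzoate, via cyclohexadiene adduct 8 (not isolated), via bis(trimethylsilyl) ether 9 (not isolated)
Conditions: 5 (1.5 equiv), 7 (1.0 equiv), toluene, argon, dark, 0 → 60 °C; then 1 M aq HCl, THF, 0 °C
Reagents that add atoms: none
Why: Normal-electron-demand Diels–Alder reaction of a 1-alkoxy-1,3-bis(silyloxy)diene with an alkynoate followed by aromatisation, the known route to resorcylates, is applied here to a fully substituted diene and a bromoalkyne. The methyl-bearing terminus of 5 (largest HOMO coefficient, future C8) engages the bromine-bearing β-carbon of 7 (largest LUMO coefficient, future C8a) ahead of the union of the ketene acetal carbon (C5) with the α-carbon (C4a), a single-step but strongly asynchronous process that gives 8. Ring A is closed intermolecularly as a six-membered carbocycle from a four-carbon and a two-carbon piece, both ring bonds arising in the same event. The sp3 centres C5 and C8 of 8 need no control, because 1,4-elimination of methanol across them removes both and gives 9, whose two aryl silyl ethers fall to the dilute acid. Regioselectivity follows from the matched polarisation of the partners, the outward methyl group (3Z) keeps the s-cis form accessible, and the isolated trisubstituted prenyl alkene cannot compete as diene or dienophile. Chemoselectivity against bromine transfer to the diene and against addition–elimination at C8a is sought with a non-polar solvent, no Lewis acid, darkness and slow warming, and the excess of 5 takes up the methanol that would otherwise protonate the ketene acetal.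

**Step 6**
Reactants: 10 methyl 2-bromo-4,6-dihydroxy-3-methyl-5-prenylbenzoate
Product: 11 methyl 2-bromo-4,6-bis(methoxymethoxy)-3-methyl-5-prenylbenzoate
Conditions: NaH (3 equiv), MOMCl (3 equiv), DMF, 0 °C → rt
Reagents that add atoms: chloromethyl methyl ether, COCCl
Why: MOM ether formation by O-alkylation of the sodium phenoxides (Williamson type): the strong base is chosen because one phenol is hydrogen-bonded to the ester and both are flanked by two substituents, while the shielded ester, the aryl bromide and the alkene are inert.

**Step 7**
Reactants: 11 methyl 2-bromo-4,6-bis(methoxymethoxy)-3-methyl-5-prenylbenzoate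
Product: 12 [2-bromo-4,6-bis(methoxymethoxy)-3-methyl-5-prenylphenyl]methanol
Conditions: i-Bu2AlH (3 equiv), CH2Cl2, −78 → 0 °C; aq potassium sodium tartrate
Reagents that add atoms: none
Why: Exhaustive hydride reduction of the ester with i-Bu2AlH is preferred to a partial reduction, which cannot be stopped dependably on a doubly ortho-substituted benzoate, and aryl bromide, acetals and alkene do not react at or below 0 °C.

**Step 8**
Reactants: 12 [2-bromo-4,6-bis(methoxymethoxy)-3-methyl-5-prenylphenyl]methanol
Product: 13 2-bromo-4,6-bis(methoxymethoxy)-3-methyl-5-prenylbenzaldehyde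
Conditions: Dess–Martin periodinane (1.2 equiv), pyridine, CH2Cl2, 0 °C → rt
Reagents that add atoms: none
Why: Dess–Martin oxidation of a benzylic alcohol stops cleanly at the aldehyde, and the pyridine buffer keeps the released acetic acid away from the acetals and the prenyl alkene.

**Step 9**
Reactants: 14 2-chloro-1-(3,4-dihydroxyphenyl)ethanone
Product: 16 1-(3,4-dihydroxyphenyl)-2-hydroxyethanone, via formate ester 15 (not isolated)
Conditions: HCO2Na (4 equiv), HCO2H (buffer), EtOH–H2O, reflux, N2
Reagents that add atoms: sodium formate, [Na+].[O-]C=O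
Why: SN2 displacement of the α-chloro ketone by formate followed by hydrolysis of the labile formate ester in the same hot aqueous medium (formate route to α-ketols) avoids hydroxide, which would invite epoxide or Favorskii-type pathways and catechol oxidation.

**Step 10**
Reactants: 16 1-(3,4-dihydroxyphenyl)-2-hydroxyethanone
Product: 17 1-[3,4-bis(methoxymethoxy)phenyl]-2-(methoxymethoxy)ethanone
Conditions: MOMCl (6 equiv), i-Pr2NEt (8 equiv), CH2Cl2–DMF, 0 °C → rt
Reagents that add atoms: chloromethyl methyl ether, COCCl
Why: MOM protection with an amine base covers the two phenols and the primary ketol hydroxyl in one operation without the strong base that could enolise or isomerise the α-ketol.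

**Step 11**
Reactants: 17 1-[3,4-bis(methoxymethoxy)phenyl]-2-(methoxymethoxy)ethanone; 13 2-bromo-4,6-bis(methoxymethoxy)-3-methyl-5-prenylbenzaldehyde
Product: 18 3-[2-bromo-4,6-bis(methoxymethoxy)-3-methyl-5-prenylphenyl]-1-[3,4-bis(methoxymethoxy)phenyl]-3-hydroxy-2-(methoxymethoxy)propan-1-one (racemic mixture of diastereomers)
Conditions: 17 (1.2 equiv), LiN(SiMe3)2, THF, −78 °C; 13, −78 °C; AcOH in THF at −78 °C
Reagents that add atoms: none
Why: Directed (crossed) lithium enolate aldol addition: 17 has a single enolisable position and 13 has none, the cold acidic quench forestalls retro-aldol cleavage, and the two new stereocentres may form as any mixture because steps 12 and 13 turn both into sp2 carbons.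

**Step 12**
Reactants: 18 the aldol adduct
Product: 19 1-[2-bromo-4,6-bis(methoxymethoxy)-3-methyl-5-prenylphenyl]-3-[3,4-bis(methoxymethoxy)phenyl]-2-(methoxymethoxy)propane-1,3-dione (keto/enol mixture)
Conditions: Dess–Martin periodinane (1.2 equiv), pyridine, CH2Cl2, 0 °C → rt
Reagents that add atoms: none
Why: Dess–Martin oxidation of a β-hydroxy ketone to the 1,3-diketone works under near-neutral conditions that avoid retro-aldol cleavage and elimination, and a small excess of oxidant limits attack on the enolisable C3–H.

**Step 13**
Reactants: 19 the 2-(methoxymethoxy)-1,3-diketone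
Product: 20 2-[3,4-bis(methoxymethoxy)phenyl]-3,5,7-tris(methoxymethoxy)-8-methyl-6-prenyl-4H-chromen-4-one
Conditions: CuI (10 mol %), 1,10-phenanthroline (20 mol %), K2CO3 (2 equiv), dry DMF, 100 °C, argon
Reagents that add atoms: none
Why: Intramolecular Ullmann-type O-arylation of a β-diketone enolate, a known entry to chromones and flavones from 1-(2-haloaryl)-1,3-diketones: the diketonate holds monovalent copper next to the C8a–Br bond, the ortho acyl group also allows uncatalysed addition–elimination, only the ring B enolate oxygen can reach C8a in a six-membered closure, and acetals and alkene tolerate carbonate.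

**Step 14**
Reactants: 20 the penta-MOM flavonol
Product: 21 8-methyl-6-prenylquercetin
Conditions: HCl (1.25 M in MeOH), MeOH–THF, 0 → 40 °C, argon
Reagents that add atoms: none
Why: Acid-catalysed acetal exchange of the five MOM ethers with methanol, the customary last step for prenylated flavonoids, is run dilute and barely warm and is stopped at full conversion so that protonation of the C6 prenyl alkene next to O5 and O7 stays slow.

**Compound list**
1 | methyl 3-oxopentanoate | CCC(=O)CC(=O)OC | starting material
2 | prenyl bromide | CC(C)=CCBr | starting material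
3 | methyl 2-prenyl-3-oxopentanoate (racemic) | CCC(=O)C(CC=C(C)C)C(=O)OC | intermediate
4 | methyl 2-prenyl-3-(trimethylsilyloxy)pent-2-enoate (E/Z mixture) | CCC(O[Si](C)(C)C)=C(CC=C(C)C)C(=O)OC | intermediate
5 | (1Z,3Z)-1-methoxy-2-prenyl-1,3-bis(trimethylsilyloxy)penta-1,3-diene | CO/C(O[Si](C)(C)C)=C(CC=C(C)C)/C(O[Si](C)(C)C)=C/C | intermediate
6 | methyl propiolate | C#CC(=O)OC | starting material
7 | methyl 3-bromopropiolate | COC(=O)C#CBr | intermediate
8 | methyl 2-bromo-6-methoxy-3-methyl-5-prenyl-4,6-bis(trimethylsilyloxy)cyclohexa-1,4-diene-1-carboxylate (two transient centres, configuration irrelevant) | COC(=O)C1=C(Br)C(C)C(O[Si](C)(C)C)=C(CC=C(C)C)C1(OC)O[Si](C)(C)C | intermediate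
9 | methyl 2-bromo-3-methyl-5-prenyl-4,6-bis(trimethylsilyloxy)benzoate | COC(=O)c1c(Br)c(C)c(O[Si](C)(C)C)c(CC=C(C)C)c1O[Si](C)(C)C | intermediate
10 | methyl 2-bromo-4,6-dihydroxy-3-methyl-5-prenylbenzoate | COC(=O)c1c(Br)c(C)c(O)c(CC=C(C)C)c1O | intermediate
11 | methyl 2-bromo-4,6-bis(methoxymethoxy)-3-methyl-5-prenylbenzoate | COC(=O)c1c(Br)c(C)c(OCOC)c(CC=C(C)C)c1OCOC | intermediate
12 | [2-bromo-4,6-bis(methoxymethoxy)-3-methyl-5-prenylphenyl]methanol | OCc1c(Br)c(C)c(OCOC)c(CC=C(C)C)c1OCOC | intermediate
13 | 2-bromo-4,6-bis(methoxymethoxy)-3-methyl-5-prenylbenzaldehyde | O=Cc1c(Br)c(C)c(OCOC)c(CC=C(C)C)c1OCOC | intermediate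
14 | 2-chloro-1-(3,4-dihydroxyphenyl)ethanone | O=C(CCl)c1ccc(O)c(O)c1 | starting material
15 | 2-(3,4-dihydroxyphenyl)-2-oxoethyl formate | O=COCC(=O)c1ccc(O)c(O)c1 | intermediate
16 | 1-(3,4-dihydroxyphenyl)-2-hydroxyethanone | O=C(CO)c1ccc(O)c(O)c1 | intermediate
17 | 1-[3,4-bis(methoxymethoxy)phenyl]-2-(methoxymethoxy)ethanone | COCOCC(=O)c1ccc(OCOC)c(OCOC)c1 | intermediate
18 | 3-[2-bromo-4,6-bis(methoxymethoxy)-3-methyl-5-prenylphenyl]-1-[3,4-bis(methoxymethoxy)phenyl]-3-hydroxy-2-(methoxymethoxy)propan-1-one (diastereomer mixture) | COCOC(C(O)c1c(Br)c(C)c(OCOC)c(CC=C(C)C)c1OCOC)C(=O)c1ccc(OCOC)c(OCOC)c1 | intermediate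
19 | 1-[2-bromo-4,6-bis(methoxymethoxy)-3-methyl-5-prenylphenyl]-3-[3,4-bis(methoxymethoxy)phenyl]-2-(methoxymethoxy)propane-1,3-dione | COCOC(C(=O)c1c(Br)c(C)c(OCOC)c(CC=C(C)C)c1OCOC)C(=O)c1ccc(OCOC)c(OCOC)c1 | intermediate
20 | 2-[3,4-bis(methoxymethoxy)phenyl]-3,5,7-tris(methoxymethoxy)-8-methyl-6-prenyl-4H-chromen-4-one | COCOc1ccc(cc1OCOC)-c1oc2c(C)c(OCOC)c(CC=C(C)C)c(OCOC)c2c(=O)c1OCOC | intermediate
21 | 8-methyl-6-prenylquercetin, 2-(3,4-dihydroxyphenyl)-3,5,7-trihydroxy-8-methyl-6-(3-methylbut-2-en-1-yl)-4H-chromen-4-one | CC(C)=CCc1c(O)c(C)c2oc(-c3ccc(O)c(O)c3)c(O)c(=O)c2c1O | target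

**Step count**
Total step count: 14.
Longest linear sequence: 11 steps (1, 2, 3, 5, 6, 7, 8, 11, 12, 13, 14).

**Steps most likely to fail**

**Step 5.** Transfer of bromine from the sp carbon to the nucleophilic diene terminus may outpace ring closure. So may conjugate addition followed by expulsion of bromide. Crowding at both diene termini may also slow the cycloaddition until the diene is lost to protonation.

The fallback sets out from 5 and 6 and returns at 11. It keeps the halogen out of the cycloaddition and introduces it afterwards by directed metalation.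
- Diene 5 and methyl propiolate 6 are heated in toluene (80–110 °C) and worked up with dilute acid. The same polarity match should give methyl 2,4-dihydroxy-5-methyl-3-prenylbenzoate F1.
- NaH and MOMCl in DMF convert this into methyl 2,4-bis(methoxymethoxy)-5-methyl-3-prenylbenzoate F2.
- Its only ring C–H (future C8a) lies ortho to the ester. It is magnesiated with (2,2,6,6-tetramethylpiperidin-1-yl)magnesium chloride–lithium chloride (TMPMgCl·LiCl) in THF, 0 °C → rt, to give [2-(methoxycarbonyl)-3,5-bis(methoxymethoxy)-6-methyl-4-prenylphenyl]magnesium chloride F3.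
- F3 is quenched cold with 1,2-dibromo-1,1,2,2-tetrachloroethane to give 11.

This bromine donor reacts only with the carbanion, so the prenyl alkene is spared. Electrophilic bromination is not an option, because the position is meta to both oxygens.

**Step 14.** Protonation of the prenyl alkene in the Brønsted acid may lead to ring closure onto the neighbouring O5 or O7, or to addition of solvent. Either process may compete with the slow cleavage of the hindered C7 acetal.

The fallback sets out from 20 and returns at 21. It exchanges the acetals for silyl ethers in a medium without free protons.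
- Me3SiOTf and 2,2'-bipyridyl in MeCN, 0 °C → rt, should turn all five MOM ethers into silyl ethers. The product is 2-[3,4-bis(trimethylsilyloxy)phenyl]-8-methyl-6-prenyl-3,5,7-tris(trimethylsilyloxy)-4H-chromen-4-one F4, and the methoxymethyl groups are carried off on the bipyridyl nitrogen.
- Addition of water at rt then hydrolyses the labile aryl and enol silyl ethers to 21.

**Step 11.** The congested adduct may revert to its components (retro-aldol) during the reaction or on oxidation. Addition to the doubly ortho-substituted aldehyde may also be slow.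

The fallback sets out from 13 and 17 and returns at 19, bypassing 18 and step 12. It makes the C3–C4 bond at the acid oxidation level, where the product is withdrawn from equilibrium as its diketonate.
- Pinnick oxidation of 13 (NaClO2, NaH2PO4, 2-methylbut-2-ene, t-BuOH–H2O) gives 2-bromo-4,6-bis(methoxymethoxy)-3-methyl-5-prenylbenzoic acid F5.
- 1-(Methylsulfonyl)benzotriazole and Et3N in THF at reflux give 1-[2-bromo-4,6-bis(methoxymethoxy)-3-methyl-5-prenylbenzoyl]-1H-benzotriazole F6.
- The lithium enolate of 17 (2 equiv, LiN(SiMe3)2, THF, −78 °C → rt) is C-acylated by this reagent. Mild acidic work-up delivers 19.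

**Further compounds**
F1 | step 5 | methyl 2,4-dihydroxy-5-methyl-3-prenylbenzoate | COC(=O)c1cc(C)c(O)c(CC=C(C)C)c1O
F2 | step 5 | methyl 2,4-bis(methoxymethoxy)-5-methyl-3-prenylbenzoate | COC(=O)c1cc(C)c(OCOC)c(CC=C(C)C)c1OCOC
F3 | step 5 | [2-(methoxycarbonyl)-3,5-bis(methoxymethoxy)-6-methyl-4-prenylphenyl]magnesium chloride | COC(=O)c1c([Mg]Cl)c(C)c(OCOC)c(CC=C(C)C)c1OCOC
F4 | step 14 | 2-[3,4-bis(trimethylsilyloxy)phenyl]-8-methyl-6-prenyl-3,5,7-tris(trimethylsilyloxy)-4H-chromen-4-one | CC(C)=CCc1c(O[Si](C)(C)C)c(C)c2oc(-c3ccc(O[Si](C)(C)C)c(O[Si](C)(C)C)c3)c(O[Si](C)(C)C)c(=O)c2c1O[Si](C)(C)C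
F5 | step 11 | 2-bromo-4,6-bis(methoxymethoxy)-3-methyl-5-prenylbenzoic acid | OC(=O)c1c(Br)c(C)c(OCOC)c(CC=C(C)C)c1OCOC
F6 | step 11 | 1-[2-bromo-4,6-bis(methoxymethoxy)-3-methyl-5-prenylbenzoyl]-1H-benzotriazole | O=C(c1c(Br)c(C)c(OCOC)c(CC=C(C)C)c1OCOC)n1nnc2ccccc12
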